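The cyclohexanol ring (ring C: C1–C4, C4a, C9b of the cis-hexahydrodibenzofuran) is closed by inserting a two-carbon vinyl unit, the future C3 and C4, between C2 and the acetal-level ring-fusion carbon C4a. The precursor is a 2-methoxy-2,3-dihydrobenzofuran whose quaternary C9b carries a 2-borylethyl arm. Its vinyl boronate complex attacks the oxocarbenium ion at C4a, and 1,2-migration of C2 from boron to C3 contracts the transient seven-membered boracycle to ring C. One operation thus forms C4–C4a and C2–C3 and leaves boron on C3, where the hydroxyl is needed. The Z,Z-bis-acrylamide macrolactam is built afterwards.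

Key step: step 6

Remark: atom numbers follow dibenzo[b,d]furan numbering of the core (ring C = C1, C2, C3, C4, C4a, C9b; O5; C8 is para to O5). The target core is (3R,4aR,9bS).
Assumption: the sense of induction of the acyl-transfer catalyst in step 3 is not known for this 3-vinyl substrate; the catalyst antipode that delivers (R)-6 is used.

Step 1
Reactants: 1 benzofuran-2(3H)-one; 2 acetaldehyde
Product: 3 3-ethylidenebenzofuran-2(3H)-one (E/Z mixture)
Conditions: TiCl4, pyridine, THF, 0 °C → rt
Reagents that add atoms: acetaldehyde (2), CC=O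
Why: Knoevenagel condensation under Lehnert conditions, where TiCl4/pyridine enolises the acidic C3 methylene and dehydrates the aldol adduct without the lactone aminolysis that secondary amines would cause; no stereocenter is formed.

Step 2
Reactants: 3 3-ethylidenebenzofuran-2(3H)-one; 4 benzyl chloroformate
Product: 5 benzyl (3-vinylbenzofuran-2-yl) carbonate
Conditions: NaN(SiMe3)2 (1.1 equiv), THF, −78 °C; then 4, −78 → 0 °C
Reagents that add atoms: benzyl chloroformate (4), O=C(Cl)OCc1ccccc1
Why: γ-Deprotonation gives the aromatic 3-vinylbenzofuran-2-olate, which the hard chloroformate acylates on oxygen (enol carbonate formation).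

Step 3
Reactants: 5 benzyl (3-vinylbenzofuran-2-yl) carbonate
Product: 6 benzyl (R)-2-oxo-3-vinyl-2,3-dihydrobenzofuran-3-carboxylate
Conditions: TADMAP [3-(1-acetoxy-2,2,2-triphenylethyl)-4-(dimethylamino)pyridine], one enantiomer, 5 mol%, CH2Cl2, 0 °C → rt
Reagents that add atoms: none
Why: Catalytic asymmetric O-to-C carboxyl transfer (Steglich/Black rearrangement), in which the chiral N-acylpyridinium/benzofuranolate ion pair recombines at C3 on one enantiotopic face and so sets the quaternary stereocenter (the future C9b) under catalyst control.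

Step 4
Reactants: 6 benzyl (R)-2-oxo-3-vinyl-2,3-dihydrobenzofuran-3-carboxylate
Product: 8 benzyl (3S)-2-methoxy-3-vinyl-2,3-dihydrobenzofuran-3-carboxylate (mixture of C2 epimers), via lactol 7 (not isolated)
Conditions: i-Bu2AlH (1.05 equiv), CH2Cl2, −78 °C; aq. KNaC4H4O6 work-up; crude lactol in MeOH, PPTS (cat.), rt
Reagents that add atoms: methanol, CO
Why: Chemoselective partial reduction followed by Fischer acetalisation: i-Bu2AlH attacks the strained aryl lactone carbonyl faster than the benzyl ester and the aluminium acetal survives at −78 °C, so reduction stops at the lactol; the two carbonyl carbons stay at different oxidation levels, so the quaternary center cannot scramble, and the acetal epimers converge later.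

Step 5
Reactants: 8 benzyl (3S)-2-methoxy-3-vinyl-2,3-dihydrobenzofuran-3-carboxylate
Product: 9 benzyl (3S)-2-methoxy-3-[2-(4,4,5,5-tetramethyl-1,3,2-dioxaborolan-2-yl)ethyl]-2,3-dihydrobenzofuran-3-carboxylate (mixture of C2 epimers)
Conditions: [Ir(cod)Cl]2 (1.5 mol%), dppe (3 mol%), pinacolborane (1.2 equiv), CH2Cl2, rt
Reagents that add atoms: pinacolborane, B1OC(C)(C)C(C)(C)O1
Why: Iridium-catalysed anti-Markovnikov hydroboration of the terminal alkene puts boron on the terminal carbon (the future C2); no stereocenter is formed.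

Step 6
Reactants: 9 benzyl (3S)-2-methoxy-3-[2-(4,4,5,5-tetramethyl-1,3,2-dioxaborolan-2-yl)ethyl]-2,3-dihydrobenzofuran-3-carboxylate; 10 tetravinylstannane
Product: 14 benzyl (3R,4aR,9bS)-3-hydroxy-1,2,3,4,4a,9b-hexahydrodibenzo[b,d]furan-9b-carboxylate, via vinyllithium 11 (not isolated), via vinyl boronate complex 12 (not isolated), via cyclised boronic ester 13 (not isolated)
Conditions: MeLi (1.05 equiv), 10 (0.27 equiv), Et2O, 0 °C; transfer to 9, THF, −78 °C; Et3SiOTf (1.2 equiv), 0.02 M, −78 → −40 °C; then aq. NaOH, 30% H2O2, 0 °C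
Reagents that add atoms: tetravinylstannane (10), C=C[Sn](C=C)(C=C)C=C; hydrogen peroxide, OO
Why: Proposed new method: vinyllithium adds to the pinacol boronate to give the tetracoordinate vinyl boronate 12, Et3SiOTf ionises the methyl acetal to the 3,3-disubstituted benzofuran-1-ium (oxocarbenium) ion, its C4a is attacked by the terminal vinyl carbon, and the electron-poor carbon created next to boron triggers 1,2-migration of the C2 alkyl group from boron to C3, so that C4–C4a and C2–C3 form in one operation; because the tether forces both bonds onto the same face of the vinyl group, the shift is expected to run through the short-lived α-boryl cation, not the usual concerted anti pathway. The closest known reaction type is the electrophile-induced 1,2-metallate rearrangement of vinyl boronate complexes with carbenium-type electrophiles (the intermolecular three-component coupling), together with the silyl-triflate-triggered 1,2-shift of boronate complexes onto an oxygen leaving group. Ring C closes by a 7-endo-trig attack of the vinyl group on the exocyclic oxocarbenium carbon to a transient seven-membered boracycle, followed by ring contraction that extrudes boron to an exocyclic position on the six-membered carbocycle. C4a is set cis to the C1 arm because the nucleophile is tethered through C9b and a trans-fused product cannot form; C3 is set by a chair-like array in which the planar cation holds the aryl group axial and the bulky boronate pseudo-equatorial, that is cis to the C4a–O bond, and the C–B oxidation is stereoretentive. The step needs intramolecular capture to beat silylation of the boronate oxygen and intermolecular coupling, which the gem-disubstituted C9b tether, high dilution and low temperature should secure.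

Step 7
Reactants: 14 benzyl (3R,4aR,9bS)-3-hydroxy-1,2,3,4,4a,9b-hexahydrodibenzo[b,d]furan-9b-carboxylate
Product: 15 (3R,4aR,9bS)-3-hydroxy-1,2,3,4,4a,9b-hexahydrodibenzo[b,d]furan-9b-carbaldehyde
Conditions: i-Bu2AlH (2.3 equiv), CH2Cl2/toluene, −78 °C; aq. KNaC4H4O6 work-up
Reagents that add atoms: none
Why: Partial reduction of the neopentyl-type benzyl ester by i-Bu2AlH, where the hindered tetrahedral aluminate is stable at −78 °C and releases the aldehyde only on work-up (the C3 alkoxide consumes one equivalent).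

Step 8
Reactants: 15 (3R,4aR,9bS)-3-hydroxy-1,2,3,4,4a,9b-hexahydrodibenzo[b,d]furan-9b-carbaldehyde; 16 methyl bis(2,2,2-trifluoroethyl)phosphonoacetate
Product: 17 methyl (Z)-3-[(3R,4aR,9bS)-3-hydroxy-1,2,3,4,4a,9b-hexahydrodibenzo[b,d]furan-9b-yl]prop-2-enoate
Conditions: 16 (2.2 equiv), KN(SiMe3)2 (2.2 equiv), 18-crown-6, THF, −78 °C
Reagents that add atoms: methyl bis(2,2,2-trifluoroethyl)phosphonoacetate (16), COC(=O)CP(=O)(OCC(F)(F)F)OCC(F)(F)F
Why: Still–Gennari olefination, in which the bis(trifluoroethyl)phosphonate eliminates fast from the kinetic adduct and should give the Z-enoate; the non-enolisable α-quaternary aldehyde cannot epimerise.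

Step 9
Reactants: 17 methyl (Z)-3-[(3R,4aR,9bS)-3-hydroxy-1,2,3,4,4a,9b-hexahydrodibenzo[b,d]furan-9b-yl]prop-2-enoate
Product: 18 (Z)-3-[(3R,4aR,9bS)-3-hydroxy-1,2,3,4,4a,9b-hexahydrodibenzo[b,d]furan-9b-yl]prop-2-enoic acid
Conditions: LiOH, THF/H2O (3:1), 0 °C → rt; then 1 M HCl to pH 3
Reagents that add atoms: water, O
Why: Saponification of the unhindered methyl ester, with retention of the Z geometry since no reversible conjugate addition operates under these conditions.

Step 10
Reactants: 18 (Z)-3-[(3R,4aR,9bS)-3-hydroxy-1,2,3,4,4a,9b-hexahydrodibenzo[b,d]furan-9b-yl]prop-2-enoic acid; 19 ethyl propiolate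
Product: 20 (Z)-3-[(3R,4aR,9bS)-8-[(Z)-3-ethoxy-3-oxoprop-1-en-1-yl]-3-hydroxy-1,2,3,4,4a,9b-hexahydrodibenzo[b,d]furan-9b-yl]prop-2-enoic acid
Conditions: Pd(OAc)2 (5 mol%), CF3CO2H/CH2Cl2 (4:1), rt, dark; then aq. NaHCO3/MeOH
Reagents that add atoms: ethyl propiolate (19), C#CC(=O)OCC
Why: Fujiwara hydroarylation, a trans-addition of the aryl C–H bond across the propiolate in CF3CO2H that should give the cis (Z) cinnamate, with the ring oxygen directing attack to the para position C8; the transient trifluoroacetate of the C3 alcohol is cleaved in the work-up.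

Step 11
Reactants: 20 (Z)-3-[(3R,4aR,9bS)-8-[(Z)-3-ethoxy-3-oxoprop-1-en-1-yl]-3-hydroxy-1,2,3,4,4a,9b-hexahydrodibenzo[b,d]furan-9b-yl]prop-2-enoic acid; 21 tert-butyl (4-aminobutyl)[3-(tert-butoxycarbonylamino)propyl]carbamate (N1,N4-bis-Boc-spermidine)
Product: 22 ethyl (Z)-3-[(3R,4aR,9bS)-9b-[(Z)-3-[[4-[(tert-butoxycarbonyl)[3-(tert-butoxycarbonylamino)propyl]amino]butyl]amino]-3-oxoprop-1-en-1-yl]-3-hydroxy-1,2,3,4,4a,9b-hexahydrodibenzo[b,d]furan-8-yl]prop-2-enoate
Conditions: EDC·HCl, HOBt, i-Pr2NEt, CH2Cl2, 0 °C → rt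
Reagents that add atoms: N1,N4-bis-Boc-spermidine (21), NCCCCN(CCCNC(=O)OC(C)(C)C)C(=O)OC(C)(C)C
Why: Carbodiimide/HOBt amide coupling of the free acrylic acid with the only free (primary) amine of 21; the ethyl cinnamate and the alcohol should not react.

Step 12
Reactants: 22 the ethyl cinnamate amide from step 11
Product: 23 (Z)-3-[(3R,4aR,9bS)-9b-[(Z)-3-[[4-[(tert-butoxycarbonyl)[3-(tert-butoxycarbonylamino)propyl]amino]butyl]amino]-3-oxoprop-1-en-1-yl]-3-hydroxy-1,2,3,4,4a,9b-hexahydrodibenzo[b,d]furan-8-yl]prop-2-enoic acid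
Conditions: LiOH, THF/MeOH/H2O, 0 °C → rt; 1 M HCl to pH 4 at 0 °C
Reagents that add atoms: water, O
Why: Saponification of the ethyl cinnamate; the Boc groups and the secondary amide are stable to LiOH.

Step 13
Reactants: 23 the cinnamic acid from step 12; 24 N-hydroxysuccinimide
Product: 25 the N-hydroxysuccinimide ester of 23 (2,5-dioxopyrrolidin-1-yl (Z)-cinnamate, otherwise unchanged)
Conditions: EDC·HCl, 24, CH2Cl2, 0 °C → rt, dark
Reagents that add atoms: N-hydroxysuccinimide (24), ON1C(=O)CCC1=O
Why: Active-ester formation with a carbodiimide; without an acyl-transfer catalyst the secondary alcohol should not be acylated.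

Step 14
Reactants: 25 the N-hydroxysuccinimide ester
Product: 27 target macrolactam (CNP0243477.1), via deprotected diamine 26 (not isolated)
Conditions: CF3CO2H/CH2Cl2 (1:4), 0 °C; evaporate; slow addition (syringe pump) to i-Pr2NEt, MeCN (0.5 mM), rt, dark
Reagents that add atoms: none
Why: Acidolysis removes both Boc groups without touching the active ester, and at high dilution the unhindered primary amine should acylate much faster than the dialkylamine (chemoselective aminolysis, macrolactamisation) to close the 20-membered ring with both Z alkenes and all three stereocenters intact.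

Compound list
1 | benzofuran-2(3H)-one (2-coumaranone) | O=C1Cc2ccccc2O1 | starting material
2 | acetaldehyde | CC=O | starting material
3 | 3-ethylidenebenzofuran-2(3H)-one (E/Z mixture) | CC=C1C(=O)Oc2ccccc12 | intermediate
4 | benzyl chloroformate | O=C(Cl)OCc1ccccc1 | starting material
5 | benzyl (3-vinylbenzofuran-2-yl) carbonate | C=Cc1c(OC(=O)OCc2ccccc2)oc2ccccc12 | intermediate
6 | benzyl (R)-2-oxo-3-vinyl-2,3-dihydrobenzofuran-3-carboxylate | O=C(OCc1ccccc1)[C@]2(C=C)C(=O)Oc3ccccc23 | intermediate
7 | benzyl (3S)-2-hydroxy-3-vinyl-2,3-dihydrobenzofuran-3-carboxylate (lactol, C2 epimers, not isolated) | O=C(OCc1ccccc1)[C@]2(C=C)C(O)Oc3ccccc23 | intermediate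
8 | benzyl (3S)-2-methoxy-3-vinyl-2,3-dihydrobenzofuran-3-carboxylate (C2 epimers) | O=C(OCc1ccccc1)[C@]2(C=C)C(OC)Oc3ccccc23 | intermediate
9 | benzyl (3S)-2-methoxy-3-[2-(4,4,5,5-tetramethyl-1,3,2-dioxaborolan-2-yl)ethyl]-2,3-dihydrobenzofuran-3-carboxylate (C2 epimers) | O=C(OCc1ccccc1)[C@]2(CCB4OC(C)(C)C(C)(C)O4)C(OC)Oc3ccccc23 | intermediate
10 | tetravinylstannane | C=C[Sn](C=C)(C=C)C=C | starting material
11 | vinyllithium (not isolated) | [Li]C=C | intermediate
12 | lithium vinyl boronate complex of 9 (not isolated) | [Li+].O=C(OCc1ccccc1)[C@]2(CC[B-]4(C=C)OC(C)(C)C(C)(C)O4)C(OC)Oc3ccccc23 | intermediate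
13 | benzyl (3R,4aR,9bS)-3-(4,4,5,5-tetramethyl-1,3,2-dioxaborolan-2-yl)-1,2,3,4,4a,9b-hexahydrodibenzo[b,d]furan-9b-carboxylate (not isolated) | O=C(OCc1ccccc1)[C@]23CC[C@@H](B4OC(C)(C)C(C)(C)O4)C[C@H]2Oc2ccccc23 | intermediate
14 | benzyl (3R,4aR,9bS)-3-hydroxy-1,2,3,4,4a,9b-hexahydrodibenzo[b,d]furan-9b-carboxylate | O=C(OCc1ccccc1)[C@]23CC[C@@H](O)C[C@H]2Oc2ccccc23 | intermediate
15 | (3R,4aR,9bS)-3-hydroxy-1,2,3,4,4a,9b-hexahydrodibenzo[b,d]furan-9b-carbaldehyde | O=C[C@]23CC[C@@H](O)C[C@H]2Oc2ccccc23 | intermediate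
16 | methyl bis(2,2,2-trifluoroethyl)phosphonoacetate | COC(=O)CP(=O)(OCC(F)(F)F)OCC(F)(F)F | starting material
17 | methyl (Z)-3-[(3R,4aR,9bS)-3-hydroxy-1,2,3,4,4a,9b-hexahydrodibenzo[b,d]furan-9b-yl]prop-2-enoate | COC(=O)/C=C\[C@]23CC[C@@H](O)C[C@H]2Oc2ccccc23 | intermediate
18 | (Z)-3-[(3R,4aR,9bS)-3-hydroxy-1,2,3,4,4a,9b-hexahydrodibenzo[b,d]furan-9b-yl]prop-2-enoic acid | OC(=O)/C=C\[C@]23CC[C@@H](O)C[C@H]2Oc2ccccc23 | intermediate
19 | ethyl propiolate | C#CC(=O)OCC | starting material
20 | (Z)-3-[(3R,4aR,9bS)-8-[(Z)-3-ethoxy-3-oxoprop-1-en-1-yl]-3-hydroxy-1,2,3,4,4a,9b-hexahydrodibenzo[b,d]furan-9b-yl]prop-2-enoic acid | OC(=O)/C=C\[C@]23CC[C@@H](O)C[C@H]2Oc2ccc(cc23)/C=C\C(=O)OCC | intermediate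
21 | tert-butyl (4-aminobutyl)[3-(tert-butoxycarbonylamino)propyl]carbamate (N1,N4-bis-Boc-spermidine) | NCCCCN(CCCNC(=O)OC(C)(C)C)C(=O)OC(C)(C)C | starting material
22 | ethyl (Z)-cinnamate bearing the N8-linked bis-Boc-spermidine (Z)-acrylamide at C9b (3R,4aR,9bS) | O=C(NCCCCN(CCCNC(=O)OC(C)(C)C)C(=O)OC(C)(C)C)/C=C\[C@]23CC[C@@H](O)C[C@H]2Oc2ccc(cc23)/C=C\C(=O)OCC | intermediate
23 | corresponding (Z)-cinnamic acid (3R,4aR,9bS) | O=C(NCCCCN(CCCNC(=O)OC(C)(C)C)C(=O)OC(C)(C)C)/C=C\[C@]23CC[C@@H](O)C[C@H]2Oc2ccc(cc23)/C=C\C(=O)O | intermediate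
24 | N-hydroxysuccinimide | ON1C(=O)CCC1=O | starting material
25 | N-hydroxysuccinimide ester of 23 (3R,4aR,9bS) | O=C(NCCCCN(CCCNC(=O)OC(C)(C)C)C(=O)OC(C)(C)C)/C=C\[C@]23CC[C@@H](O)C[C@H]2Oc2ccc(cc23)/C=C\C(=O)ON1C(=O)CCC1=O | intermediate
26 | Boc-free diamine active ester (bis-trifluoroacetate salt in the flask, drawn as free base, not isolated) | O=C(NCCCCNCCCN)/C=C\[C@]23CC[C@@H](O)C[C@H]2Oc2ccc(cc23)/C=C\C(=O)ON1C(=O)CCC1=O | intermediate
27 | target macrolactam, (3R,4aR,9bS) core with two (Z)-acrylamides and free N4 and C3–OH | O=C1/C=C\[C@]23CC[C@@H](O)C[C@H]2Oc2ccc(cc23)/C=C\C(=O)NCCCNCCCCN1 | target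

Total step count: 14. Longest linear sequence: 14 steps (from 1; all other components are purchased).

Steps most likely to fail

Step 6 (proposed new method). The silyl triflate may attack the boronate oxygen instead of the acetal, the cation may couple intermolecularly, or migration may deliver the C3 epimer. The fallback makes the two bonds in two known steps. It sets out from 8: hydroboration with 9-BBN should give the B-alkyl-9-borabicyclononane adduct F1 (not isolated), and B-alkyl Suzuki–Miyaura coupling with vinyl bromide (PdCl2(dppf), aq. K3PO4, THF/DMF) should give the butenyl acetal F2. Cation–olefin (Prins-type) cyclisation of F2 in CF3CO2H/CH2Cl2 at 0 °C should close ring C through the terminal alkene carbon, with equatorial capture of the C3 cation, to the trifluoroacetate F3. Methanolysis (NaHCO3, MeOH) returns to the route at 14.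

Step 3. Facial discrimination in the ion pair may be poor for the new 3-vinyl substrate, or the acyl group may be transferred to the vinyl terminus. The fallback replaces asymmetric catalysis by resolution. It sets out from 5: rearrangement with achiral DMAP should give the racemic C-acylated lactone F4, which is resolved by preparative chromatography on a chiral stationary phase; the (R)-enantiomer returns to the route at 6.

Step 10. The arene may be too weakly nucleophilic, attack may go ortho to oxygen, or the Z alkenes may isomerise in acid. The fallback uses cross-coupling and semi-hydrogenation. It sets out from 18: iodination para to the ring oxygen (N-iodosuccinimide, cat. CF3CO2H, MeCN) should give the aryl iodide F5, and Sonogashira coupling with 19 (Pd(PPh3)2Cl2, CuI, K2CO3, THF) the aryl propiolate F6. Lindlar semi-hydrogenation (H2, Pd/CaCO3 poisoned with Pb(OAc)2, quinoline) returns to the route at 20.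

Further compounds
F1 | step 6 | benzyl (3S)-3-[2-(9-borabicyclo[3.3.1]nonan-9-yl)ethyl]-2-methoxy-2,3-dihydrobenzofuran-3-carboxylate | O=C(OCc1ccccc1)[C@]2(CCB4C5CCCC4CCC5)C(OC)Oc3ccccc23
F2 | step 6 | benzyl (3S)-3-(but-3-en-1-yl)-2-methoxy-2,3-dihydrobenzofuran-3-carboxylate | O=C(OCc1ccccc1)[C@]2(CCC=C)C(OC)Oc3ccccc23
F3 | step 6 | benzyl (3R,4aR,9bS)-3-(trifluoroacetoxy)-1,2,3,4,4a,9b-hexahydrodibenzo[b,d]furan-9b-carboxylate | O=C(OCc1ccccc1)[C@]23CC[C@@H](OC(=O)C(F)(F)F)C[C@H]2Oc2ccccc23
F4 | step 3 | racemic benzyl 2-oxo-3-vinyl-2,3-dihydrobenzofuran-3-carboxylate | O=C(OCc1ccccc1)C2(C=C)C(=O)Oc3ccccc23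
F5 | step 10 | (Z)-3-[(3R,4aR,9bS)-3-hydroxy-8-iodo-1,2,3,4,4a,9b-hexahydrodibenzo[b,d]furan-9b-yl]prop-2-enoic acid | OC(=O)/C=C\[C@]23CC[C@@H](O)C[C@H]2Oc2ccc(I)cc23
F6 | step 10 | (Z)-3-[(3R,4aR,9bS)-8-(3-ethoxy-3-oxoprop-1-yn-1-yl)-3-hydroxy-1,2,3,4,4a,9b-hexahydrodibenzo[b,d]furan-9b-yl]prop-2-enoic acid | OC(=O)/C=C\[C@]23CC[C@@H](O)C[C@H]2Oc2ccc(cc23)C#CC(=O)OCC
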